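**Plan**
1. Cuts (unprimed = indole bound through N1, primed = N–H indole bound through C3′; prenyl = 3-methylbut-2-en-1-yl): the benzene ring of the unprimed indole (C3a, C4–C7, C7a) is taken back to a cyclohexanone. Its pyrrole ring (N1, C2, C3, C3a, C7a) is then opened at N1–C2 and N1–C7a. N1–C3′ is never made by coupling, because it is the C–NH2 bond of a 3-aminoindole.
2. Enabling feature: the prenyl-bearing C6 stands para to C3a, so it maps onto C5 of a cyclohexane-1,3-dione whose C2 becomes C3a. The mirror plane through C2 and C5 makes the two ring carbonyls equivalent, and either may become C7a.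
3. Dione branch: Cu-catalysed prenylation of a 3,5-dimethoxyphenyl Grignard reagent, Birch reduction and hydrolysis, reductive C2-alkylation with glyoxal monoacetal, then acetal hydrolysis.
4. Amine branch: the primed indole is bought as 6-bromoindole, then tosylated, nitrated at C3′, prenylated by Stille coupling and reduced with zinc.
5. Ring order: the unprimed pyrrole ring closes when the two branches are joined. Its carbocycle is aromatised afterwards (C4 reduction, dehydration, DDQ), and detosylation ends the route.
6. Stereochemistry: the target has no stereocentre and no E/Z alkene. C6 is a racemic sp3 centre from the union until the DDQ step, where it becomes planar.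

Key step: step 9

Assumption: the 1,3-diones are drawn as diketo tautomers although they are largely enolised, and the tricarbonyl precursor is drawn open-chain although it should rest mainly as its cyclic hemiacetal; the forms interconvert and react alike.

**Step 1**
Reactants: 1 1-bromo-3,5-dimethoxybenzene; 2 prenyl bromide (1-bromo-3-methylbut-2-ene)
Product: 4 1,3-dimethoxy-5-prenylbenzene, via arylmagnesium bromide 3 (not isolated)
Conditions: Mg, THF, 45 °C; then CuI (10 mol %), 2, −20 → 0 °C
Reagents that add atoms: none
Why: Copper-catalysed coupling of an aryl Grignard reagent with an allylic bromide is a standard way to prenylarenes, and the gem-dimethyl terminus of 2 steers the aryl group to the CH2 end (SN2 rather than SN2′).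

**Step 2**
Reactants: 4 1,3-dimethoxy-5-prenylbenzene
Product: 6 5-prenylcyclohexane-1,3-dione, via bis(enol ether) diene 5 (not isolated)
Conditions: Li, NH3(l), THF, t-BuOH, −78 → −33 °C; solid NH4Cl, NH3 evaporated; crude 5, 1 M aq. HCl, THF, 0 °C → rt
Reagents that add atoms: water, O
Why: In the Birch reduction the two methoxy groups keep their carbons sp2, so hydrogen is added at the carbon between them and at the prenyl-bearing carbon, the isolated trisubstituted alkene is not reduced by Li/NH3 and t-BuOH buffers the amide base that could shift it, and dilute acid then hydrolyses the bis(enol ether) 5 to the 1,3-dione.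

**Step 3**
Reactants: 6 5-prenylcyclohexane-1,3-dione; 7 2,2-dimethoxyacetaldehyde (commercial aqueous solution)
Product: 9 2-(2,2-dimethoxyethyl)-5-prenylcyclohexane-1,3-dione, via alkylidene dione 8 (not isolated)
Conditions: Hantzsch ester (diethyl 2,6-dimethyl-1,4-dihydropyridine-3,5-dicarboxylate, 1.05 equiv), L-proline (20 mol %), MeOH, 25 °C
Reagents that add atoms: none
Why: Three-component reductive alkylation (proline-catalysed Knoevenagel condensation, then hydride transfer from the Hantzsch ester to the electron-poor alkylidene 8) gives C2-monoalkylation of cyclic 1,3-diones under near-neutral conditions, avoids the O-alkylation and Feist–Benary furan formation that halide electrophiles bring, and does not touch the unactivated prenyl alkene.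

**Step 4**
Reactants: 9 2-(2,2-dimethoxyethyl)-5-prenylcyclohexane-1,3-dione
Product: 10 2-(2-oxoethyl)-5-prenylcyclohexane-1,3-dione (rests as its cyclic hemiacetal; used crude)
Conditions: 1 M aq. HCl, THF, 0 °C → rt, short contact; extractive work-up, used at once
Reagents that add atoms: water, O
Why: Acid-catalysed acetal hydrolysis in a water-rich medium frees the aldehyde, which rests as the five-membered hemiacetal with the enol oxygen, while the low temperature and short contact time hold back dehydration to the furan and hydration of the prenyl alkene.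

**Step 5**
Reactants: 11 6-bromoindole
Product: 12 6-bromo-1-tosylindole
Conditions: NaH, DMF, 0 °C; TsCl, 0 °C → rt
Reagents that add atoms: p-toluenesulfonyl chloride, Cc1ccc(cc1)S(=O)(=O)Cl
Why: N-Sulfonylation of the sodium indolide is routine, and the tosyl group tames the ring for nitration, stabilises the later 3-aminoindole against autoxidation and blocks N1′ as a competing nucleophile.

**Step 6**
Reactants: 12 6-bromo-1-tosylindole
Product: 13 6-bromo-3-nitro-1-tosylindole
Conditions: fuming HNO3, Ac2O, −60 → 0 °C
Reagents that add atoms: nitric acid, O[N+](=O)[O-]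
Why: Electrophilic nitration of N-arylsulfonylindoles with acetyl nitrate at low temperature goes to C3′, the most nucleophilic carbon left, with C6′ already occupied by bromine, and it is placed before prenylation because the reagent would attack a trisubstituted alkene.

**Step 7**
Reactants: 13 6-bromo-3-nitro-1-tosylindole; 14 tributyl(3-methylbut-2-en-1-yl)stannane
Product: 15 3-nitro-6-prenyl-1-tosylindole
Conditions: Pd(PPh3)4 (5 mol %), toluene (degassed), 100 °C
Reagents that add atoms: none
Why: Stille coupling runs without base, which the nucleophile-sensitive N-sulfonyl-3-nitroindole needs, the electron-poor C–Br bond adds readily to zerovalent palladium, and prenylstannanes transfer the allyl group mainly through its unsubstituted CH2 terminus to give the linear prenylarene.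

**Step 8**
Reactants: 15 3-nitro-6-prenyl-1-tosylindole
Product: 16 3-amino-6-prenyl-1-tosylindole (used crude)
Conditions: Zn dust, AcOH, THF, 0 °C → rt, Ar; filtered, aq. NaHCO3 wash, used at once
Reagents that add atoms: none
Why: Zinc in acetic acid reduces the aromatic nitro group by stepwise electron and proton transfer without touching the isolated alkene or the sulfonamide, and the air-sensitive amine is carried on at once.

**Step 9**
Reactants: 10 2-(2-oxoethyl)-5-prenylcyclohexane-1,3-dione; 16 3-amino-6-prenyl-1-tosylindole
Product: 17 6-prenyl-1-(6-prenyl-1-tosylindol-3-yl)-6,7-dihydro-1H-indol-4(5H)-one (racemic)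
Conditions: AcOH, Ar, rt → 70 °C
Reagents that add atoms: none
Why: The amino group of 16 condenses with the aldehyde and with one ring carbonyl of 10 (which reacts as a vinylogous acid to give an enaminone), the resulting cyclic hemiaminal loses water, and the pyrrole ring N1–C2–C3–C3a–C7a is complete with N1–C2 and N1–C7a newly made. This is a Paal–Knorr pyrrole synthesis, the closest known use being the condensation of 2-(2-oxoalkyl)cyclohexane-1,3-diones with anilines in acetic acid to give 1-aryl-6,7-dihydroindol-4(5H)-ones. The one ring formed closes by 5-exo-trig attack of nitrogen on the second carbonyl group, followed by dehydrative aromatisation. No stereocentre is set under control: C6, prochiral in 10, becomes stereogenic when one of the two carbonyls is consumed, 17 is racemic, and the centre disappears in step 11. The regiochemical demand, prenyl at C6 and not at C5, is met by the mirror plane through C2 and C5 of 10, which makes the two ring carbonyls enantiotopic so that either one leads to the same constitution. The chemoselectivity demand, pyrrole rather than furan, rests on the weak acid, on a primary amine that should trap the aldehyde faster than the hemiacetal dehydrates, and on the N-tosyl group, which damps C2′ of the aminoindole as a rival nucleophile.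

**Step 10**
Reactants: 17 6-prenyl-1-(6-prenyl-1-tosylindol-3-yl)-6,7-dihydro-1H-indol-4(5H)-one
Product: 19 6-prenyl-1-(6-prenyl-1-tosylindol-3-yl)-6,7-dihydro-1H-indole (racemic), via carbinol 18 (not isolated)
Conditions: LiAlH4, THF, 0 °C; aq. potassium sodium tartrate work-up; crude 18, PPTS (10 mol %), 4 Å MS, toluene, rt
Reagents that add atoms: none
Why: LiAlH4 is strong enough for 1,2-reduction of the vinylogous amide carbonyl while N-arylsulfonylindoles survive it at 0 °C, and the pyrrol-3-yl carbinol 18 ionises so easily that catalytic PPTS suffices for E1 loss of water toward C5, the only neighbouring carbon that carries hydrogen.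

**Step 11**
Reactants: 19 6-prenyl-1-(6-prenyl-1-tosylindol-3-yl)-6,7-dihydro-1H-indole
Product: 20 6-prenyl-1-(6-prenyl-1-tosylindol-3-yl)-1H-indole
Conditions: DDQ (1.05 equiv), CH2Cl2, 0 °C
Reagents that add atoms: none
Why: In this quinone dehydrogenation DDQ abstracts hydride from the dihydro ring to give a cation stabilised by the pyrrole, loss of a proton completes the benzene ring and turns sp3 C6 into the aromatic prenyl-bearing carbon, and this aromatisation-driven process should be fast enough at 0 °C for one equivalent of oxidant to be used up before the prenyl CH2 groups react.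

**Step 12**
Reactants: 20 6-prenyl-1-(6-prenyl-1-tosylindol-3-yl)-1H-indole
Product: 21 6-prenyl-3-(6-prenylindol-1-yl)-1H-indole (6,6′-diprenyl-1′H-1,3′-biindole, the target)
Conditions: KOH, MeOH/THF/H2O, 60 °C
Reagents that add atoms: none
Why: Hydroxide attacks sulfur of the N-sulfonylindole and expels the stabilised indolide, a standard detosylation that leaves both alkenes and the N1–C3′ bond untouched.

**Compound list**
1 | 1-bromo-3,5-dimethoxybenzene | COc1cc(Br)cc(OC)c1 | starting material
2 | prenyl bromide | CC(C)=CCBr | starting material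
3 | 3,5-dimethoxyphenylmagnesium bromide | COc1cc([Mg]Br)cc(OC)c1 | intermediate
4 | 1,3-dimethoxy-5-prenylbenzene | COc1cc(CC=C(C)C)cc(OC)c1 | intermediate
5 | 1,5-dimethoxy-3-prenylcyclohexa-1,4-diene (achiral) | COC1=CC(CC=C(C)C)C=C(OC)C1 | intermediate
6 | 5-prenylcyclohexane-1,3-dione (achiral) | O=C1CC(CC=C(C)C)CC(=O)C1 | intermediate
7 | 2,2-dimethoxyacetaldehyde | COC(OC)C=O | starting material
8 | 2-(2,2-dimethoxyethylidene)-5-prenylcyclohexane-1,3-dione | COC(OC)C=C1C(=O)CC(CC=C(C)C)CC1=O | intermediate
9 | 2-(2,2-dimethoxyethyl)-5-prenylcyclohexane-1,3-dione (enolised, no fixed configuration) | COC(OC)CC1C(=O)CC(CC=C(C)C)CC1=O | intermediate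
10 | 2-(2-oxoethyl)-5-prenylcyclohexane-1,3-dione (in equilibrium with 2-hydroxy-6-prenyl-2,3,6,7-tetrahydrobenzofuran-4(5H)-one, no fixed configuration) | O=CCC1C(=O)CC(CC=C(C)C)CC1=O | intermediate
11 | 6-bromoindole | Brc1ccc2cc[nH]c2c1 | starting material
12 | 6-bromo-1-tosylindole | Cc1ccc(cc1)S(=O)(=O)n1ccc2ccc(Br)cc21 | intermediate
13 | 6-bromo-3-nitro-1-tosylindole | Cc1ccc(cc1)S(=O)(=O)n1cc([N+](=O)[O-])c2ccc(Br)cc21 | intermediate
14 | tributyl(3-methylbut-2-en-1-yl)stannane | CCCC[Sn](CCCC)(CCCC)CC=C(C)C | starting material
15 | 3-nitro-6-prenyl-1-tosylindole | Cc1ccc(cc1)S(=O)(=O)n1cc([N+](=O)[O-])c2ccc(CC=C(C)C)cc21 | intermediate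
16 | 3-amino-6-prenyl-1-tosylindole | Nc1cn(S(=O)(=O)c2ccc(C)cc2)c2cc(CC=C(C)C)ccc12 | intermediate
17 | 6-prenyl-1-(6-prenyl-1-tosylindol-3-yl)-6,7-dihydro-1H-indol-4(5H)-one (racemic at C6) | O=C1CC(CC=C(C)C)Cc2c1ccn2-c1cn(S(=O)(=O)c2ccc(C)cc2)c2cc(CC=C(C)C)ccc12 | intermediate
18 | 6-prenyl-1-(6-prenyl-1-tosylindol-3-yl)-4,5,6,7-tetrahydro-1H-indol-4-ol (racemic, mixture of C4 epimers) | OC1CC(CC=C(C)C)Cc2c1ccn2-c1cn(S(=O)(=O)c2ccc(C)cc2)c2cc(CC=C(C)C)ccc12 | intermediate
19 | 6-prenyl-1-(6-prenyl-1-tosylindol-3-yl)-6,7-dihydro-1H-indole (racemic at C6) | CC(C)=CCC1C=Cc2ccn(-c3cn(S(=O)(=O)c4ccc(C)cc4)c4cc(CC=C(C)C)ccc34)c2C1 | intermediate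
20 | 6-prenyl-1-(6-prenyl-1-tosylindol-3-yl)-1H-indole | CC(C)=CCc1ccc2ccn(-c3cn(S(=O)(=O)c4ccc(C)cc4)c4cc(CC=C(C)C)ccc34)c2c1 | intermediate
21 | 6-prenyl-3-(6-prenylindol-1-yl)-1H-indole (achiral) | CC(C)=CCc1ccc2c(-n3ccc4ccc(CC=C(C)C)cc43)c[nH]c2c1 | target

**Step count**
- Total: 12 steps.
- Longest linear sequence: 8 steps (steps 1–4 followed by 9–12; the branch of steps 5–8 is equally long).

**Steps most likely to fail**

Step 9. Ring closure of the tricarbonyl through its own enol oxygen with loss of water, together with air oxidation of the amine, may outrun the double condensation. The fallback replaces the Paal–Knorr union by a Hantzsch-type pyrrole annulation in which nitrogen is fixed on the six-membered ring first.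
- It sets out from 6 and 16. Condensation in toluene with catalytic AcOH and azeotropic removal of water should give the enaminone 3-[(6-prenyl-1-tosylindol-3-yl)amino]-5-prenylcyclohex-2-en-1-one F1.
- F1 is heated with aqueous chloroacetaldehyde and NaOAc in ethanol. The enaminone carbon adds to the aldehyde, nitrogen displaces chloride and water is lost.
- The sequence comes back to the route at 17 and makes steps 3 and 4 unnecessary.

Step 2. Base-induced migration of the side-chain double bond into conjugation with the arene, followed by its reduction, may erode the Birch step, as may reductive loss of a methoxy group. The fallback builds the alkene only after the dissolving-metal step. It sets out from 3.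
- Opening of ethylene oxide with 3 should give 2-(3,5-dimethoxyphenyl)ethanol F2.
- Li/NH3/t-BuOH reduction of F2 should give 2-(3,5-dimethoxycyclohexa-2,5-dien-1-yl)ethanol F3.
- Parikh–Doering oxidation (SO3·pyridine, DMSO, Et3N) keeps the enol ethers under basic conditions and should give (3,5-dimethoxycyclohexa-2,5-dien-1-yl)acetaldehyde F4.
- A Wittig reaction of F4 with isopropylidenetriphenylphosphorane (from isopropyltriphenylphosphonium iodide and n-BuLi) comes back to the route at 5, which is hydrolysed to 6 as in the second half of step 2.

Step 11. Hydride abstraction from the doubly activated (allylic and benzylic) CH2 groups of the prenyl chains may compete with dehydrogenation of the ring. The fallback aromatises at the ketone oxidation level and removes the oxygen afterwards, so no quinone oxidant is needed. It sets out from 17.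
- Soft enolisation (TMSOTf, Et3N, CH2Cl2, 0 °C) should give the silyl enol ether 6-prenyl-1-(6-prenyl-1-tosylindol-3-yl)-4-(trimethylsilyloxy)-6,7-dihydro-1H-indole F5.
- Saegusa–Ito oxidation of F5 with Pd(OAc)2 in MeCN gives a dienone that tautomerises to 6-prenyl-1-(6-prenyl-1-tosylindol-3-yl)-1H-indol-4-ol F6.
- PhNTf2 and Et3N should convert F6 into the aryl triflate 6-prenyl-1-(6-prenyl-1-tosylindol-3-yl)-1H-indol-4-yl trifluoromethanesulfonate F7.
- Palladium-catalysed formate reduction of F7 (Pd(OAc)2, PPh3, HCO2H, Et3N, DMF, 60 °C) comes back to the route at 20, bypassing steps 10 and 11.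

**Further compounds**
F1 | step 9 | 3-[(6-prenyl-1-tosylindol-3-yl)amino]-5-prenylcyclohex-2-en-1-one (racemic) | O=C1C=C(Nc2cn(S(=O)(=O)c3ccc(C)cc3)c3cc(CC=C(C)C)ccc23)CC(CC=C(C)C)C1
F2 | step 2 | 2-(3,5-dimethoxyphenyl)ethanol | COc1cc(CCO)cc(OC)c1
F3 | step 2 | 2-(3,5-dimethoxycyclohexa-2,5-dien-1-yl)ethanol | COC1=CC(CCO)C=C(OC)C1
F4 | step 2 | (3,5-dimethoxycyclohexa-2,5-dien-1-yl)acetaldehyde | COC1=CC(CC=O)C=C(OC)C1
F5 | step 11 | 6-prenyl-1-(6-prenyl-1-tosylindol-3-yl)-4-(trimethylsilyloxy)-6,7-dihydro-1H-indole (racemic) | C[Si](C)(C)OC1=CC(CC=C(C)C)Cc2c1ccn2-c1cn(S(=O)(=O)c2ccc(C)cc2)c2cc(CC=C(C)C)ccc12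
F6 | step 11 | 6-prenyl-1-(6-prenyl-1-tosylindol-3-yl)-1H-indol-4-ol | Oc1cc(CC=C(C)C)cc2c1ccn2-c1cn(S(=O)(=O)c2ccc(C)cc2)c2cc(CC=C(C)C)ccc12
F7 | step 11 | 6-prenyl-1-(6-prenyl-1-tosylindol-3-yl)-1H-indol-4-yl trifluoromethanesulfonate | O=S(=O)(Oc1cc(CC=C(C)C)cc2c1ccn2-c1cn(S(=O)(=O)c2ccc(C)cc2)c2cc(CC=C(C)C)ccc12)C(F)(F)F
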